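**Plan**

- Retrosynthesis: the galloyl ester at O7 is cut first, then ring C is cut at O1–C2 and at C3–C4.
- Enabling feature: in ring C the O1–C8a–C4a–C4 unit is a masked 1-oxadiene (an o-quinone methide of ring A), and the trans C2-aryl/C3-oxygen pair is a masked (E)-2-arylvinyl ester.
- Forward: a ring A 2-hydroxybenzyl alcohol (three steps from 2,4,6-trihydroxybenzaldehyde) and a ring B (E)-enol acetate (three steps from 3,4-bis(benzyloxy)benzaldehyde) are joined in a hetero-Diels–Alder reaction that closes ring C.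
- End game: acetate and silyl ether are removed, O7 is acylated with benzyl-protected galloyl chloride, and the six benzyl ethers are hydrogenolysed.
- Stereochemistry: C2 and C3 arise together in the cycloaddition, trans from the (E)-alkene and in absolute terms from a chiral phosphoric acid; no later step touches them.

Key step: step 7

Assumption: the enantiomer of the phosphoric acid is chosen so that it leads to the (2R,3S) adduct; the sense of induction is to be established on the first run.

**Route**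

Step 1
Reactants: 1 2,4,6-trihydroxybenzaldehyde
Product: 2 2,6-dihydroxy-4-(triisopropylsilyloxy)benzaldehyde
Conditions: TIPSCl (1.05 equiv), imidazole, DMF, 0 °C
Reagents that add atoms: chlorotriisopropylsilane, CC(C)[Si](Cl)(C(C)C)C(C)C
Why: Regioselective phenol silylation; the 4-hydroxyl is the only one neither flanked by nor hydrogen-bonded to the formyl group, so the bulky silyl chloride should react there first.

Step 2
Reactants: 2 2,6-dihydroxy-4-(triisopropylsilyloxy)benzaldehyde
Product: 3 2-(benzyloxy)-6-hydroxy-4-(triisopropylsilyloxy)benzaldehyde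
Conditions: BnOH, PPh3, DIAD, THF, 0 °C → rt
Reagents that add atoms: benzyl alcohol, OCc1ccccc1
Why: Mitsunobu etherification under neutral conditions that spare the aryl silyl ether; once one ortho hydroxyl is benzylated the other is locked in the hydrogen bond to the aldehyde and should stay free.

Step 3
Reactants: 3 2-(benzyloxy)-6-hydroxy-4-(triisopropylsilyloxy)benzaldehyde
Product: 4 3-(benzyloxy)-2-(hydroxymethyl)-5-(triisopropylsilyloxy)phenol
Conditions: NaBH4, THF/MeOH, 0 °C; pH 7 buffer work-up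
Reagents that add atoms: none
Why: Borohydride reduction of the aldehyde; the cold, buffered work-up is meant to keep the electron-rich 2-hydroxybenzyl alcohol from ionising before step 7.

Step 4
Reactants: 5 3,4-bis(benzyloxy)benzaldehyde; 6 bis[(pinacolato)boryl]methane
Product: 7 2-[(E)-2-(3,4-bis(benzyloxy)phenyl)ethenyl]-4,4,5,5-tetramethyl-1,3,2-dioxaborolane
Conditions: 6, LiTMP (lithium 2,2,6,6-tetramethylpiperidide), THF, 0 °C; then 5, −78 °C → rt
Reagents that add atoms: none
Why: Boron-Wittig olefination; the lithiated gem-diboronate adds to the aldehyde and syn boron–oxygen elimination should give the (E)-alkenylboronate.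

Step 5
Reactants: 7 2-[(E)-2-(3,4-bis(benzyloxy)phenyl)ethenyl]-4,4,5,5-tetramethyl-1,3,2-dioxaborolane
Product: 8 potassium [(E)-2-(3,4-bis(benzyloxy)phenyl)ethenyl]trifluoroborate
Conditions: aq. KHF2, MeOH, rt
Reagents that add atoms: potassium hydrogen difluoride, F.[F-].[K+]
Why: Standard fluoride exchange of a pinacol boronate to the trifluoroborate, the form used in the copper coupling that follows.

Step 6
Reactants: 8 potassium [(E)-2-(3,4-bis(benzyloxy)phenyl)ethenyl]trifluoroborate
Product: 9 (E)-2-[3,4-bis(benzyloxy)phenyl]vinyl acetate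
Conditions: AcOH, CuBr (10 mol %), DMAP (20 mol %), 4 Å MS, O2 (1 atm), MeCN, 60 °C
Reagents that add atoms: acetic acid, CC(=O)O
Why: Chan–Lam-type oxidative C–O coupling of an alkenyltrifluoroborate with a carboxylic acid; transmetalation to copper and C–O reductive elimination from trivalent copper proceed with retention, so the (E)-geometry should be kept.

Step 7
Reactants: 4 3-(benzyloxy)-2-(hydroxymethyl)-5-(triisopropylsilyloxy)phenol; 9 (E)-2-[3,4-bis(benzyloxy)phenyl]vinyl acetate
Product: 11 (2R,3S)-5-(benzyloxy)-2-[3,4-bis(benzyloxy)phenyl]-7-(triisopropylsilyloxy)chroman-3-yl acetate, via o-quinone methide 10 (not isolated)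
Conditions: TRIP [3,3'-bis(2,4,6-triisopropylphenyl)-1,1'-binaphthyl-2,2'-diyl hydrogen phosphate] (10 mol %, using the enantiomer that gives the (2R,3S) adduct), 4 Å MS, PhMe, −20 °C; 4 added slowly to 9 (2 equiv)
Reagents that add atoms: none
Why: Proposed new method: the phosphoric acid should dehydrate the electron-rich 2-hydroxybenzyl alcohol 4 to the o-quinone methide 10, which stays hydrogen-bonded to the catalyst and reacts as a 1-oxadiene in an inverse-electron-demand hetero-Diels–Alder reaction with enol acetate 9; the closest known reaction types are the cycloaddition of o-quinone methides with anethole-type (E)-β-substituted styrenes to trans-2-aryl-3-substituted chromans and the chiral phosphoric acid catalysed [4+2] of o-quinone methides with enamides and hydroxystyrenes. Ring C is closed by the [4+2] itself, the exocyclic methide carbon bonding to the acetoxy-bearing carbon (C4–C3) and the carbonyl oxygen to the benzylic carbon (O1–C2); in the stepwise limit this is a 6-exo-trig capture of the 4-benzyloxybenzyl cation by the phenolic oxygen. C2 and C3 are set together: the suprafacial addition carries the (E)-geometry of the alkene over into the 2,3-trans arrangement, which is also the more stable diequatorial one, while the absolute sense has to come from the chiral phosphate that holds the quinone methide oxygen and screens one face of the approaching alkene. The step needs O1–C2 regiochemistry, secured because positive charge at C2 is stabilised far better by the para-benzyloxyphenyl ring than charge at C3 by the acetoxy group. It also needs the cycloaddition to outrun self-condensation of 10 with the nucleophilic ring A, which the slow addition of 4 to an excess of 9 and the sieves (removal of the water formed) are meant to secure.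

Step 8
Reactants: 11 (2R,3S)-5-(benzyloxy)-2-[3,4-bis(benzyloxy)phenyl]-7-(triisopropylsilyloxy)chroman-3-yl acetate
Product: 12 (2R,3S)-5-(benzyloxy)-2-[3,4-bis(benzyloxy)phenyl]chromane-3,7-diol
Conditions: K2CO3, MeOH/THF, rt → 40 °C
Reagents that add atoms: none
Why: Base-mediated methanolysis (transesterification of the acetate and cleavage of the base-labile aryl silyl ether); with O4' benzylated no quinone methide ring opening is possible, so C2 and C3 should not epimerise.

Step 9
Reactants: 13 3,4,5-tris(benzyloxy)benzoic acid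
Product: 14 3,4,5-tris(benzyloxy)benzoyl chloride
Conditions: (COCl)2, cat. DMF, CH2Cl2, 0 °C → rt
Reagents that add atoms: oxalyl chloride, O=C(Cl)C(=O)Cl
Why: Acid chloride formation through the Vilsmeier-type chloroiminium species generated from oxalyl chloride and DMF.

Step 10
Reactants: 12 (2R,3S)-5-(benzyloxy)-2-[3,4-bis(benzyloxy)phenyl]chromane-3,7-diol; 14 3,4,5-tris(benzyloxy)benzoyl chloride
Product: 15 (2R,3S)-5-(benzyloxy)-2-[3,4-bis(benzyloxy)phenyl]-3-hydroxychroman-7-yl 3,4,5-tris(benzyloxy)benzoate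
Conditions: 14 (1.05 equiv) added slowly, Et3N, CH2Cl2, −20 → 0 °C
Reagents that add atoms: none
Why: Chemoselective O-acylation; with triethylamine and no acyl-transfer catalyst the acidic 7-phenol reacts as its phenoxide much faster than the hindered secondary 3-hydroxyl.

Step 11
Reactants: 15 (2R,3S)-5-(benzyloxy)-2-[3,4-bis(benzyloxy)phenyl]-3-hydroxychroman-7-yl 3,4,5-tris(benzyloxy)benzoate
Product: 16 (2R,3S)-2-(3,4-dihydroxyphenyl)-3,5-dihydroxychroman-7-yl 3,4,5-trihydroxybenzoate
Conditions: H2 (1 atm), Pd(OH)2/C, THF/MeOH, rt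
Reagents that add atoms: none
Why: Hydrogenolysis of the six benzyl ethers; the aryl ester and the cyclic C2–O1 ether are expected to survive these mild neutral conditions, and neither stereocentre is involved.

**Compound list**

1 | 2,4,6-trihydroxybenzaldehyde | O=Cc1c(O)cc(O)cc1O | starting material
2 | 2,6-dihydroxy-4-(triisopropylsilyloxy)benzaldehyde | O=Cc1c(O)cc(O[Si](C(C)C)(C(C)C)C(C)C)cc1O | intermediate
3 | 2-(benzyloxy)-6-hydroxy-4-(triisopropylsilyloxy)benzaldehyde | O=Cc1c(O)cc(O[Si](C(C)C)(C(C)C)C(C)C)cc1OCc1ccccc1 | intermediate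
4 | 3-(benzyloxy)-2-(hydroxymethyl)-5-(triisopropylsilyloxy)phenol | OCc1c(O)cc(O[Si](C(C)C)(C(C)C)C(C)C)cc1OCc1ccccc1 | intermediate
5 | 3,4-bis(benzyloxy)benzaldehyde | O=Cc1ccc(OCc2ccccc2)c(OCc2ccccc2)c1 | starting material
6 | bis[(pinacolato)boryl]methane, 2,2'-methylenebis(4,4,5,5-tetramethyl-1,3,2-dioxaborolane) | CC1(C)OB(CB2OC(C)(C)C(C)(C)O2)OC1(C)C | starting material
7 | 2-[(E)-2-(3,4-bis(benzyloxy)phenyl)ethenyl]-4,4,5,5-tetramethyl-1,3,2-dioxaborolane | CC1(C)OB(/C=C/c2ccc(OCc3ccccc3)c(OCc3ccccc3)c2)OC1(C)C | intermediate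
8 | potassium [(E)-2-(3,4-bis(benzyloxy)phenyl)ethenyl]trifluoroborate | [K+].F[B-](F)(F)/C=C/c1ccc(OCc2ccccc2)c(OCc2ccccc2)c1 | intermediate
9 | (E)-2-[3,4-bis(benzyloxy)phenyl]vinyl acetate | CC(=O)O/C=C/c1ccc(OCc2ccccc2)c(OCc2ccccc2)c1 | intermediate
10 | 5-(benzyloxy)-6-methylidene-3-(triisopropylsilyloxy)cyclohexa-2,4-dien-1-one (o-quinone methide, not isolated) | C=C1C(=O)C=C(O[Si](C(C)C)(C(C)C)C(C)C)C=C1OCc1ccccc1 | intermediate
11 | (2R,3S)-5-(benzyloxy)-2-[3,4-bis(benzyloxy)phenyl]-7-(triisopropylsilyloxy)chroman-3-yl acetate | CC(C)[Si](C(C)C)(C(C)C)Oc1cc(OCc2ccccc2)c2c(c1)O[C@H](c1ccc(OCc3ccccc3)c(OCc3ccccc3)c1)[C@@H](OC(C)=O)C2 | intermediate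
12 | (2R,3S)-5-(benzyloxy)-2-[3,4-bis(benzyloxy)phenyl]chromane-3,7-diol | Oc1cc(OCc2ccccc2)c2c(c1)O[C@H](c1ccc(OCc3ccccc3)c(OCc3ccccc3)c1)[C@@H](O)C2 | intermediate
13 | 3,4,5-tris(benzyloxy)benzoic acid | OC(=O)c1cc(OCc2ccccc2)c(OCc2ccccc2)c(OCc2ccccc2)c1 | starting material
14 | 3,4,5-tris(benzyloxy)benzoyl chloride | ClC(=O)c1cc(OCc2ccccc2)c(OCc2ccccc2)c(OCc2ccccc2)c1 | intermediate
15 | (2R,3S)-5-(benzyloxy)-2-[3,4-bis(benzyloxy)phenyl]-3-hydroxychroman-7-yl 3,4,5-tris(benzyloxy)benzoate | O=C(Oc1cc(OCc2ccccc2)c2c(c1)O[C@H](c1ccc(OCc3ccccc3)c(OCc3ccccc3)c1)[C@@H](O)C2)c1cc(OCc2ccccc2)c(OCc2ccccc2)c(OCc2ccccc2)c1 | intermediate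
16 | (2R,3S)-2-(3,4-dihydroxyphenyl)-3,5-dihydroxychroman-7-yl 3,4,5-trihydroxybenzoate | O=C(Oc1cc(O)c2c(c1)O[C@H](c1ccc(O)c(O)c1)[C@@H](O)C2)c1cc(O)c(O)c(O)c1 | target

**Step count**

Total step count: 11. Longest linear sequence: 7 steps (steps 1, 2, 3, 7, 8, 10, 11; the branch through steps 4, 5, 6 is equally long).

**Steps most likely to fail**

Step 7. The alkene carries no hydrogen-bond donor to anchor it to the phosphate, so facial discrimination may be poor. In addition, the quinone methide may be consumed by self-condensation before it meets the dienophile, or the regiochemistry may leak towards the 3-aryl-2-acetoxy isomer. The fallback uses known chemistry only and sets out from aldehyde 3 and trifluoroborate 8. Heating the two with dibenzylamine in DMF (Petasis-type condensation, amine elimination and 6π-electrocyclisation) should give (±)-5-(benzyloxy)-2-[3,4-bis(benzyloxy)phenyl]-7-(triisopropylsilyloxy)-2H-chromene F1. Hydroboration with BH3·SMe2 anti to the 2-aryl group and oxidation with NaBO3·4H2O should give (±)-trans-5-(benzyloxy)-2-[3,4-bis(benzyloxy)phenyl]-7-(triisopropylsilyloxy)chroman-3-ol F2. Esterification with (S)-2-methoxy-2-phenylacetic acid (DCC, DMAP) should give the (2R,3S)-chroman-3-yl (S)-2-methoxy-2-phenylacetate F3 together with its (2S,3R) diastereomer F4, which would be separated by chromatography. Methanolysis of F3 with K2CO3 in MeOH removes the auxiliary and the silyl ether and comes back to the route at diol 12.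

Step 6. The electron-rich alkenylboron species may undergo protodeboronation or oxidative homocoupling faster than C–O coupling. The fallback sets out from aldehyde 5. Wittig homologation with (methoxymethyl)triphenylphosphonium chloride and KOtBu should give 1,2-bis(benzyloxy)-4-(2-methoxyethenyl)benzene F5 as an E/Z mixture. Hydrolysis with aqueous HCl in THF should give 2-[3,4-bis(benzyloxy)phenyl]acetaldehyde F6. Enol acetylation with Ac2O and KOAc under heating should give the (E)-enol acetate together with (Z)-2-[3,4-bis(benzyloxy)phenyl]vinyl acetate F7, which would be removed by chromatography. The fallback comes back to the route at 9.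

Step 10. Competing acylation of the 3-hydroxyl may give over-acylated material, or the reaction may stall short of full conversion. The fallback replaces kinetic chemoselectivity by protecting-group differentiation and sets out from diol 12. Silylation of both hydroxyls (TBSCl, imidazole, DMF) should give (2R,3S)-5-(benzyloxy)-2-[3,4-bis(benzyloxy)phenyl]-3,7-bis(tert-butyldimethylsilyloxy)chromane F8. K2CO3 in MeOH should cleave only the aryl silyl ether to give (2R,3S)-5-(benzyloxy)-2-[3,4-bis(benzyloxy)phenyl]-3-(tert-butyldimethylsilyloxy)chroman-7-ol F9. Acylation of the only free hydroxyl with 14 (Et3N, DMAP) should give (2R,3S)-5-(benzyloxy)-2-[3,4-bis(benzyloxy)phenyl]-3-(tert-butyldimethylsilyloxy)chroman-7-yl 3,4,5-tris(benzyloxy)benzoate F10. HF·pyridine in THF removes the alkyl silyl ether and comes back to the route at 15.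

**Further compounds**

F1 | step 7 | (±)-5-(benzyloxy)-2-[3,4-bis(benzyloxy)phenyl]-7-(triisopropylsilyloxy)-2H-chromene | CC(C)[Si](C(C)C)(C(C)C)Oc1cc(OCc2ccccc2)c2c(c1)OC(c1ccc(OCc3ccccc3)c(OCc3ccccc3)c1)C=C2
F2 | step 7 | (±)-trans-5-(benzyloxy)-2-[3,4-bis(benzyloxy)phenyl]-7-(triisopropylsilyloxy)chroman-3-ol (racemate, 2R,3S enantiomer drawn) | CC(C)[Si](C(C)C)(C(C)C)Oc1cc(OCc2ccccc2)c2c(c1)O[C@H](c1ccc(OCc3ccccc3)c(OCc3ccccc3)c1)[C@@H](O)C2
F3 | step 7 | (2R,3S)-5-(benzyloxy)-2-[3,4-bis(benzyloxy)phenyl]-7-(triisopropylsilyloxy)chroman-3-yl (S)-2-methoxy-2-phenylacetate | CC(C)[Si](C(C)C)(C(C)C)Oc1cc(OCc2ccccc2)c2c(c1)O[C@H](c1ccc(OCc3ccccc3)c(OCc3ccccc3)c1)[C@@H](OC(=O)[C@@H](OC)c1ccccc1)C2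
F4 | step 7 | (2S,3R)-5-(benzyloxy)-2-[3,4-bis(benzyloxy)phenyl]-7-(triisopropylsilyloxy)chroman-3-yl (S)-2-methoxy-2-phenylacetate | CC(C)[Si](C(C)C)(C(C)C)Oc1cc(OCc2ccccc2)c2c(c1)O[C@@H](c1ccc(OCc3ccccc3)c(OCc3ccccc3)c1)[C@H](OC(=O)[C@@H](OC)c1ccccc1)C2
F5 | step 6 | 1,2-bis(benzyloxy)-4-(2-methoxyethenyl)benzene (E/Z mixture) | COC=Cc1ccc(OCc2ccccc2)c(OCc2ccccc2)c1
F6 | step 6 | 2-[3,4-bis(benzyloxy)phenyl]acetaldehyde | O=CCc1ccc(OCc2ccccc2)c(OCc2ccccc2)c1
F7 | step 6 | (Z)-2-[3,4-bis(benzyloxy)phenyl]vinyl acetate | CC(=O)O/C=C\c1ccc(OCc2ccccc2)c(OCc2ccccc2)c1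
F8 | step 10 | (2R,3S)-5-(benzyloxy)-2-[3,4-bis(benzyloxy)phenyl]-3,7-bis(tert-butyldimethylsilyloxy)chromane | CC(C)(C)[Si](C)(C)Oc1cc(OCc2ccccc2)c2c(c1)O[C@H](c1ccc(OCc3ccccc3)c(OCc3ccccc3)c1)[C@@H](O[Si](C)(C)C(C)(C)C)C2
F9 | step 10 | (2R,3S)-5-(benzyloxy)-2-[3,4-bis(benzyloxy)phenyl]-3-(tert-butyldimethylsilyloxy)chroman-7-ol | Oc1cc(OCc2ccccc2)c2c(c1)O[C@H](c1ccc(OCc3ccccc3)c(OCc3ccccc3)c1)[C@@H](O[Si](C)(C)C(C)(C)C)C2
F10 | step 10 | (2R,3S)-5-(benzyloxy)-2-[3,4-bis(benzyloxy)phenyl]-3-(tert-butyldimethylsilyloxy)chroman-7-yl 3,4,5-tris(benzyloxy)benzoate | O=C(Oc1cc(OCc2ccccc2)c2c(c1)O[C@H](c1ccc(OCc3ccccc3)c(OCc3ccccc3)c1)[C@@H](O[Si](C)(C)C(C)(C)C)C2)c1cc(OCc2ccccc2)c(OCc2ccccc2)c(OCc2ccccc2)c1
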